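In a closed flask the electrophile charged always equals what is left plus what has reacted, so we follow the left part. The electrophile is charged in the smaller amount, so its balance is the one we write. If it reacts by a step first order in itself, then the logarithm of the left part adds up the nucleophile it has met, so we compare flasks by the ratio of their left parts.

all flasks: electrophile 0.10 M
- Tuesday's: nucleophile 0.32 M; run made earlier
- Thursday's: nucleophile 1.2 M; run made earlier
- red: nucleophile 0.250 M; time 15 min
- grey: nucleophile 0.500 M; time 15 min
- blue: nucleophile 1.00 M; time 15 min

* part of the electrophile that has reacted at the end, red
* part of the electrophile that has reacted at the end, grey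
* part of the electrophile that has reacted at the end, blue
* what raising the concentration of nucleophile from its lowest to its highest value here does to the part of the electrophile that has reacted (changes below 5 percentage points count as none) (no change / it falls / it rises)

- the numbers in the tables scatter by 0.5 percentage points (one standard deviation)

| run | time / min | electrophile / % | target / % |
|---|---|---|---|
| Tuesday's | 0.500 | 85.7 | 10.7 |
| Tuesday's | 1.33 | 78.1 | 8.2 |
| Tuesday's | 2.50 | 75.4 | 5.0 |
| Tuesday's | 4.00 | 73.3 | 2.1 |
| Tuesday's | 6.00 | 71.6 | 1.3 |
| Tuesday's | 8.00 | 70.1 | 0.2 |
| Thursday's | 1.33 | 67.4 | 12.5 |
| Thursday's | 2.50 | 64.2 | 5.8 |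
| Thursday's | 4.00 | 61.9 | 2.2 |
| Thursday's | 5.00 | 61.6 | 2.1 |
| Thursday's | 6.00 | 60.9 | 0.8 |
| Thursday's | 8.00 | 59.6 | 0.7 |

(standard deviation of a reading: 0.5 percentage points)

We read the two tables row against row at equal times. At 2.50 min, Tuesday's flask holds 75.4 % and Thursday's 64.2 %, a ratio of 1.17. At 8.00 min they hold 70.1 % and 59.6 %, a ratio of 1.18. Both columns are still falling, but within the scatter their ratio stands still, so the nucleophile charge seems to act early and then stay as a constant factor.

That gives us a number to carry. The nucleophile exponent is the power of the nucleophile charge by which the left part falls at equal time, and from the last rows it reads 0.123.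

Our own reckoning gives a ratio, not amounts, and it assumes the exponent lasts beyond the readings. Going from red to blue, the left part in blue should be 0.844 of the left part in red.

The forecast gives amounts: 33 % for red, 38 % for grey and 43.5 % for blue, with the ranges 29 % to 36 %, 34.5 % to 41.5 % and 40 % to 47 %. On the trend its answer is it rises, in its words “so conversion rises with nucleophile”.

The flasks give 30.4 % in red, 36.4 % in grey and 42.1 % in blue, each inside the forecast's range. For the part reacted, raising the nucleophile from red to blue gives: it rises, by 12 percentage points. The left part in blue over that in red comes to 0.832, against our 0.844.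

    target → over-reaction product (k = 0.0170 s⁻¹)
    electrophile + nucleophile → acid set free + target (k = 0.0440 M⁻¹ s⁻¹)
    nucleophile + acid set free ⇌ protonated nucleophile, settled at all times (K = 1100 M⁻¹)
    2 nucleophile → homo dimer (k = 0.190 M⁻¹ s⁻¹)

The neighbouring flask is blue with 0.40 M of electrophile, which makes 2.50 equiv of nucleophile. No run varied the electrophile, so we try the exponent on equivalents, starting from blue's left part: 68.7 %. The neighbour leaves 67 %, so 32.6 % has reacted, less than in blue. The charge that runs out first there is the nucleophile, charged in excess, with 0.13 % of its charge left unbound at the end.

The readings stem from a simulated flask with made-up constants.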